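Begin with the neighbour of these flasks in which target, once made, simply stays; then reckon only what differs from it.

| flask | starting material | second substrate | reagent | free catalyst | time | remark |
|---|---|---|---|---|---|---|
| theta | 24 mM (fed, over 50.0 min) | 1.00 equiv | 1.10 equiv | 0.065 mol% | 50 min | all but starting material at the start; starting material goes in evenly over 50.0 min, the run ends at 50 min |
| eta | 24 mM | 1.00 equiv | 1.10 equiv | 0.065 mol% | 50 min | a closed flask charged with all of it at once and left for 50 min |
| gamma | 24 mM | 1.00 equiv (fed, over 50.0 min) | 1.10 equiv | 0.065 mol% | 50 min | a stirred flask in which second substrate is dosed at a steady rate over 50.0 min without added volume, worked up at 50 min |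
| beta | 24 mM | 1.00 equiv | 1.10 equiv | 0.065 mol% |  | a single well-mixed tank run continuously and read at steady state, 50 min in it on average |

- the set-up with the highest amount of target at the outlet or at the end, in percent of the starting material put in ("none" if the first two lie within 2 percentage points) (theta / eta / gamma / beta / none)
- amount of target at the outlet or at the end, in percent of the starting material put in, theta
- amount of target at the outlet or at the end, in percent of the starting material put in, eta
- amount of target at the outlet or at the end, in percent of the starting material put in, gamma
- amount of target at the outlet or at the end, in percent of the starting material put in, beta

- percent here means starting material units held: one side product counts as two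
- a step written with two of one species runs at k times the square of its concentration and takes two of it each time
- the stated concentrations are those of everything mixed, before any reaction; amounts are the same in each set-up
- the feed brings no volume worth counting
- run time (theta): 50 min

    starting material + free catalyst ⇌ catalyst intermediate A (K1 = 670 L mol⁻¹, k1 = 5800 L mol⁻¹ min⁻¹)
    reagent + catalyst intermediate A → free catalyst + target (k2 = 1300 L mol⁻¹ min⁻¹)
    second substrate + free catalyst ⇌ catalyst intermediate B (K3 = 21 L mol⁻¹, k3 = 5700 L mol⁻¹ min⁻¹)
    reagent + catalyst intermediate B → free catalyst + second product (k4 = 9900 L mol⁻¹ min⁻¹)
    2 second substrate → self-condensation product (k5 = 0.30 L mol⁻¹ min⁻¹)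
    starting material + target → side product (k6 = 1.8 L mol⁻¹ min⁻¹)

Here target does not stay: starting material + target → side product (k6 = 1.8 L mol⁻¹ min⁻¹). Carry one quantity, the target lifetime L, the reciprocal of that rate constant times the starting material concentration; at the charge, L is 23.1 min. That is shorter than the 50 min run, so this correction is not small. In a well-mixed tank with mean time t, target leaves at rate one over t and dies at rate one over L, so the tank keeps the share L/(L+t) of what it makes. With starting material at its charge, this is 31.6 %. My reckoning stops there: it gives a share kept and no amount made.

The forecast names gamma, with 20.5 % for theta, 25.7 % for eta, 29.5 % for gamma and 18.5 % for beta. Its ground: “Dosing the second substrate keeps starting material ahead in the race for reagent and catalyst”.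

The simulation gives 20.4 % for theta, 26.2 % for eta, 29.5 % for gamma and 18.3 % for beta, so gamma gives the most.

Strike the loss of target from beta and its target rises from 18.3 % to 39.4 %, a part of what is missing. The beta tank holds starting material at 45.7 %, so L there is 50.7 min and the tank keeps half of what it makes. Applied to the target of that struck run, this share gives 19.8 %, and beta reads 18.3 %. Gamma ends with 26.6 % starting material, so L at its end has stretched to 87.1 min.

The numbers of this flask were chosen freely; what happens was integrated by code.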